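**Plan**

- Retrosynthesis: the three benzyl-masked O–H groups are unveiled last. One C3''–CH3 bond is cut (methyl Grignard on a methyl ketone). Then C1''–C2'' is cut together with a temporary O5–C3'' bond (o-quinone methide plus 2-methoxypropene). Finally C6–C1'' is cut (formaldehyde onto tri-O-benzylkaempferol).
- Enabling feature: the benzylic carbon C1'' sits on C6 of ring A, ortho to the free 5-OH. O5=C5–C6=C1'' is therefore a latent 1-oxadiene (an A-ring o-quinone methide) whose methide carbon can bond to C2''.
- Forward: kaempferol → 3,7,4'-tribenzyl ether → C6 formylation and reduction (C1'' joined) → [4+2] that joins C2''/C3'' and closes a temporary dihydropyran on the C5–C6 edge → acid opens that ring to the 3-oxobutyl chain → MeMgBr → hydrogenolysis.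
- Stereochemistry: the target has no stereocentre. The only one on the route, the ketal carbon of the cycloadduct, forms as a racemate and is erased on hydrolysis.

Key step: step 4

Remark: because the target is achiral, the "single enantiomer" is the compound itself and no enantiocontrol is needed; flavone numbering is used, with the side chain numbered C1'' (benzylic) to C3'' (carbinol).

**Step 1**
Reactants: 1 kaempferol
Product: 2 3,7,4'-tri-O-benzylkaempferol
Conditions: BnBr (3.3 equiv), K2CO3 (3.5 equiv), DMF, rt → 40 °C
Reagents that add atoms: benzyl bromide, BrCc1ccccc1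
Why: Williamson etherification in which the 5-OH, locked in a hydrogen bond to the C4 carbonyl, is the least acidic and least nucleophilic hydroxyl, so a controlled amount of benzyl bromide should alkylate O3, O7 and O4' and leave O5 free.

**Step 2**
Reactants: 2 3,7,4'-tri-O-benzylkaempferol; 3 paraformaldehyde
Product: 5 3,7,4'-tri-O-benzyl-6-formylkaempferol, via magnesium salt of the 6-hydroxymethyl flavonol 4 (not isolated)
Conditions: anhydrous MgCl2 (3 equiv), Et3N (6 equiv), (CH2O)n (8 equiv), THF, reflux; then 1 M aq. HCl
Reagents that add atoms: none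
Why: Casnati–Skattebøl magnesium-mediated ortho-formylation, in which the magnesium 5-phenoxide delivers coordinated formaldehyde to C6, the only free ortho position (C8 is para to O5 and out of reach), and the resulting hydroxymethyl alkoxide 4 is oxidised in the flask by a second formaldehyde through an Oppenauer-type hydride transfer, so the aldehyde rather than the alcohol is obtained.

**Step 3**
Reactants: 5 3,7,4'-tri-O-benzyl-6-formylkaempferol
Product: 6 3,7,4'-tri-O-benzyl-6-(hydroxymethyl)kaempferol
Conditions: NaBH4 (1.2 equiv), THF/MeOH, −10 → 0 °C; sat. aq. NH4Cl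
Reagents that add atoms: none
Why: Borohydride reduction of an aldehyde, which is far more electrophilic than the vinylogous-ester C4 carbonyl of the flavone; low temperature, a small excess of hydride and a buffered quench are chosen so that the electron-rich salicyl alkoxide is not carried on to the 6-methyl compound.

**Step 4**
Reactants: 6 3,7,4'-tri-O-benzyl-6-(hydroxymethyl)kaempferol; 7 2-methoxypropene
Product: 9 racemic 5,6-fused 2-methoxy-2-methyl-3,4-dihydro-2H-pyran ketal of 3,7,4'-tri-O-benzylkaempferol, via A-ring o-quinone methide 8 (not isolated)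
Conditions: 2-methoxypropene (20 equiv), toluene, base-washed sealed pressure tube, 150–170 °C
Reagents that add atoms: none
Why: Heating expels water across O5–H and C1''–OH and unveils the A-ring o-quinone methide 8, an electron-poor 1-oxadiene (O5=C5–C6=C1'') whose LUMO is lowered further by the cross-conjugated C4 carbonyl. The closest known reaction type is the inverse-electron-demand hetero-Diels–Alder reaction of thermally generated o-quinone methides with enol ethers, which gives 2-alkoxychromans. The dihydropyran ring closes by an intermolecular, asynchronous [4+2] cycloaddition in which C1''–C2'' forms ahead of O5–C3'', and the return of ring A to aromaticity makes the addition irreversible. The single new stereocentre, the ketal carbon C3'', arises without control as a racemate, which is acceptable because step 5 destroys it. The step needs regioselectivity, secured by polarity matching (nucleophilic CH2 terminus of the enol ether to the electrophilic methide carbon, oxocarbenium-like carbon to O5), and site selectivity, secured because O5 is the only free phenol and C6 the only carbon carrying CH2OH. The large excess of enol ether is meant to outrun self-condensation of the methide, whereas its capture by water or by the benzylic alcohol is reversible at this temperature and only returns it to the productive pool.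

**Step 5**
Reactants: 9 racemic 5,6-fused 2-methoxy-2-methyl-3,4-dihydro-2H-pyran ketal of 3,7,4'-tri-O-benzylkaempferol
Product: 11 3,7,4'-tri-O-benzyl-6-(3-oxobutyl)kaempferol, via cyclic hemiketal 10 (not isolated)
Conditions: 1 M aq. HCl, THF, rt
Reagents that add atoms: water, O
Why: Acid-catalysed hydrolysis of a mixed aryl methyl ketal through the oxocarbenium ion and the cyclic hemiketal 10, which should open to the ketone because the phenol is a good leaving group and regains its hydrogen bond to the C4 carbonyl, while benzyl ethers and the flavone are inert to dilute acid at room temperature.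

**Step 6**
Reactants: 11 3,7,4'-tri-O-benzyl-6-(3-oxobutyl)kaempferol
Product: 12 3,7,4'-tri-O-benzyl-6-(3-hydroxy-3-methylbutyl)kaempferol
Conditions: MeMgBr (3.5 equiv), THF, −40 → 0 °C; sat. aq. NH4Cl
Reagents that add atoms: methylmagnesium bromide, C[Mg]Br
Why: Grignard addition to a ketone in which the first equivalent deprotonates the 5-OH and the resulting magnesium chelate between O5 and the C4 carbonyl makes the flavone carbonyl a poor electrophile, so further reagent should add to the unhindered aliphatic methyl ketone; no stereocentre arises because the carbinol carbon carries two methyl groups, and the mild quench avoids acid-induced cyclisation onto O5.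

**Step 7**
Reactants: 12 3,7,4'-tri-O-benzyl-6-(3-hydroxy-3-methylbutyl)kaempferol
Product: 13 6-(3-hydroxy-3-methylbutyl)kaempferol
Conditions: H2 (1 atm), 10% Pd/C, EtOAc/MeOH, rt
Reagents that add atoms: none
Why: Catalytic hydrogenolysis of the three benzyl ethers under neutral conditions, where the non-benzylic tertiary alcohol and the tetrasubstituted C2=C3 bond of the flavonol should be untouched and the absence of acid prevents ring closure of the tertiary alcohol onto a neighbouring phenol.

**Compound list**

1 | kaempferol | O=c1c(O)c(-c2ccc(O)cc2)oc2cc(O)cc(O)c12 | starting material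
2 | 3,7,4'-tri-O-benzylkaempferol (3,7-bis(benzyloxy)-2-[4-(benzyloxy)phenyl]-5-hydroxy-4H-chromen-4-one) | O=c1c(OCc2ccccc2)c(-c2ccc(OCc3ccccc3)cc2)oc2cc(OCc3ccccc3)cc(O)c12 | intermediate
3 | paraformaldehyde (reacts as formaldehyde) | C=O | starting material
4 | magnesium salt of 3,7,4'-tri-O-benzyl-6-(hydroxymethyl)kaempferol (5-phenoxide/benzylic alkoxide chelate) | [Mg+2].[O-]Cc1c(OCc2ccccc2)cc2oc(-c3ccc(OCc4ccccc4)cc3)c(OCc3ccccc3)c(=O)c2c1[O-] | intermediate (not isolated)
5 | 3,7,4'-tri-O-benzyl-6-formylkaempferol (5-hydroxy-4-oxo-4H-chromene-6-carbaldehyde) | O=Cc1c(OCc2ccccc2)cc2oc(-c3ccc(OCc4ccccc4)cc3)c(OCc3ccccc3)c(=O)c2c1O | intermediate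
6 | 3,7,4'-tri-O-benzyl-6-(hydroxymethyl)kaempferol | OCc1c(OCc2ccccc2)cc2oc(-c3ccc(OCc4ccccc4)cc3)c(OCc3ccccc3)c(=O)c2c1O | intermediate
7 | 2-methoxypropene | COC(C)=C | starting material
8 | A-ring o-quinone methide, 3,7-bis(benzyloxy)-2-[4-(benzyloxy)phenyl]-6-methylidene-4H-chromene-4,5(6H)-dione | C=C1C(=O)C2=C(C=C1OCc1ccccc1)OC(c1ccc(OCc3ccccc3)cc1)=C(OCc1ccccc1)C2=O | intermediate (not isolated)
9 | racemic cyclic ketal: 2-methoxy-2-methyl-3,4-dihydro-2H-pyran fused to the C5–C6 edge of 3,7,4'-tri-O-benzylkaempferol (ring O = O5, ketal carbon = C3'', ring CH2–CH2 = C2''–C1'' on C6) | COC1(C)CCc2c(OCc3ccccc3)cc3oc(-c4ccc(OCc5ccccc5)cc4)c(OCc4ccccc4)c(=O)c3c2O1 | intermediate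
10 | racemic cyclic hemiketal (2-hydroxy-2-methyl analogue of 9) | CC1(O)CCc2c(OCc3ccccc3)cc3oc(-c4ccc(OCc5ccccc5)cc4)c(OCc4ccccc4)c(=O)c3c2O1 | intermediate (not isolated)
11 | 3,7,4'-tri-O-benzyl-6-(3-oxobutyl)kaempferol | CC(=O)CCc1c(OCc2ccccc2)cc2oc(-c3ccc(OCc4ccccc4)cc3)c(OCc3ccccc3)c(=O)c2c1O | intermediate
12 | 3,7,4'-tri-O-benzyl-6-(3-hydroxy-3-methylbutyl)kaempferol | CC(C)(O)CCc1c(OCc2ccccc2)cc2oc(-c3ccc(OCc4ccccc4)cc3)c(OCc3ccccc3)c(=O)c2c1O | intermediate
13 | 6-(3-hydroxy-3-methylbutyl)kaempferol (3,5,7-trihydroxy-6-(3-hydroxy-3-methylbutyl)-2-(4-hydroxyphenyl)-4H-chromen-4-one; achiral) | CC(C)(O)CCc1c(O)cc2oc(-c3ccc(O)cc3)c(O)c(=O)c2c1O | target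

**Step count and risks**

Total step count: 7. Longest linear sequence: 7 steps, from kaempferol 1.

Steps most likely to fail:

1. Step 4. Loss of water from the hydrogen-bonded salicyl alcohol may be slow, the methide may condense with itself faster than it is captured, or traces of acid may divert the enol ether into acetal formation with the two hydroxyls. The fallback gives up the cycloaddition and makes C1''–C2'' as an alkene. Setting out from aldehyde 5, Wittig olefination with the stabilised ylide 1-(triphenylphosphoranylidene)propan-2-one (toluene, 100 °C) should give the enone 3,7,4'-tri-O-benzyl-6-[(1E)-3-oxobut-1-en-1-yl]kaempferol F1. Homogeneous hydrogenation of its disubstituted C=C bond with Wilkinson's catalyst (H2, (Ph3P)3RhCl, benzene/EtOH) should leave the benzyl ethers, the ketone and the tetrasubstituted C2=C3 bond alone and would return the route at ketone 11.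

2. Step 2. The magnesium phenoxide may stay locked in its chelate with the C4 carbonyl and fail to deliver formaldehyde to C6, leaving the reaction incomplete. The fallback sets out from 2. Iodination with benzyltrimethylammonium dichloroiodate and CaCO3 in CH2Cl2/MeOH, which for 5-hydroxy-7-alkoxyflavones is directed ortho to the free phenol, should give 3,7,4'-tri-O-benzyl-6-iodokaempferol F2. Stille coupling with (tributylstannyl)methanol (Pd(PPh3)4, dioxane, 90 °C) would then install the CH2OH group and return the route at salicyl alcohol 6, bypassing aldehyde 5 and step 3.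

3. Step 6. The Grignard reagent may attack the flavone at C4 or C2 in competition with the side-chain ketone, or enolise the methyl ketone. The fallback sets out from 11. Wittig methylenation (Ph3P=CH2 from MePPh3Br/KOtBu, THF, 0 °C → rt, one extra equivalent for the phenol) should give 3,7,4'-tri-O-benzyl-6-(3-methylbut-3-en-1-yl)kaempferol F3. Mukaiyama hydration (cat. Co(acac)2, PhSiH3, O2, THF/iPrOH, rt) adds water in the Markovnikov sense through a tertiary radical, without a carbanion or a carbocation, and would return the route at 12.

**Further compounds**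

F1 | step 4 | 3,7,4'-tri-O-benzyl-6-[(1E)-3-oxobut-1-en-1-yl]kaempferol | CC(=O)/C=C/c1c(OCc2ccccc2)cc2oc(-c3ccc(OCc4ccccc4)cc3)c(OCc3ccccc3)c(=O)c2c1O
F2 | step 2 | 3,7,4'-tri-O-benzyl-6-iodokaempferol | Ic1c(OCc2ccccc2)cc2oc(-c3ccc(OCc4ccccc4)cc3)c(OCc3ccccc3)c(=O)c2c1O
F3 | step 6 | 3,7,4'-tri-O-benzyl-6-(3-methylbut-3-en-1-yl)kaempferol | C=C(C)CCc1c(OCc2ccccc2)cc2oc(-c3ccc(OCc4ccccc4)cc3)c(OCc3ccccc3)c(=O)c2c1O
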